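**Plan**

1. The target is read as epirobinetinidol-(4β→8)-epirobinetinidol-(4α→8)-epicatechin: top unit 2R,3R,4R (2,3-cis-3,4-trans), middle unit 2R,3R,4S (all-cis), bottom unit (−)-epicatechin (2R,3R).
2. Retrosynthesis: (a) middle C-3 is epimerised through its ketone; (b) one acid-triggered operation cuts three C–C bonds, namely middle C-4–C-8 of the bottom unit, middle C-4–C-4a (pyran ring of the middle unit) and top C-4–C-4a (pyran ring of the top unit); (c) top C-4–middle C-8 is cut to an aryllithium and an aldehyde; (d) each C-2–O-1 aryl ether is cut to a phenol and a benzylic epoxide.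
3. Forward: a trans- and a cis-epoxide made from 3,4,5-tris(benzyloxy)benzaldehyde are opened by 3-(benzyloxy)-2-bromophenol and 3-(benzyloxy)phenol; the two chains are joined by aryllithium addition; then the top pyran ring, the middle pyran ring and the middle–bottom interflavan bond form in one flask; oxidation/reduction at middle C-3 and hydrogenolysis finish.
4. Enabling feature: middle C-4 lies between C-4a (para to O-7 and ortho to O-1 of the resorcinol-type ring A of the middle unit, its only free ortho position once C-8 carries the top unit) and C-8 of the phloroglucinol-type ring A of the bottom unit, so it can be carried as an acetal carbon that is arylated twice; top C-4 is benzylic to a ring with oxygen at both ortho positions and ionises as easily. Helpers removed later: the 4-methoxy leaving group, the bromine that marks middle C-8, and the temporary 2,3-trans configuration of the middle ring.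
5. Stereochemistry: top C-2/C-3 from Jacobsen epoxidation of a Z-cinnamate (cis-epoxide, SN2 inversion at C-2); middle C-2 from Shi epoxidation (trans-epoxide, inversion at C-2); both C-4 centres by substrate control in the key step (bond formation anti to the C-3 oxygen); middle C-3 by hydride delivery anti to the two cis aryl groups; the bottom unit from the chiral pool.

Key step: step 14

**Step 1**
Reactants: 1 (−)-epicatechin
Product: 2 5,7,3',4'-tetra-O-benzyl-(−)-epicatechin
Conditions: BnBr (4.4 equiv), K2CO3, DMF, 0 °C → rt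
Reagents that add atoms: benzyl bromide, BrCc1ccccc1
Why: Williamson etherification in which carbonate deprotonates only the four phenols, so the secondary 3-OH stays free and C-2/C-3 are untouched.

**Step 2**
Reactants: 2 5,7,3',4'-tetra-O-benzyl-(−)-epicatechin
Product: 3 3,5,7,3',4'-penta-O-benzyl-(−)-epicatechin
Conditions: NaH, BnBr, Bu4NI (cat.), DMF, 0 °C → rt
Reagents that add atoms: benzyl bromide, BrCc1ccccc1
Why: Williamson etherification of the secondary alkoxide masks the bottom 3-OH, so that only one secondary alcohol is free when the middle unit is oxidised later.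

**Step 3**
Reactants: 4 3,4,5-tris(benzyloxy)benzaldehyde
Product: 5 (E)-3-[3,4,5-tris(benzyloxy)phenyl]prop-2-enal
Conditions: Ph3P=CHCHO (1.1 equiv), toluene, 90 °C
Reagents that add atoms: (triphenylphosphoranylidene)acetaldehyde, O=CC=P(c1ccccc1)(c1ccccc1)c1ccccc1
Why: Wittig olefination with a stabilised ylide should give the E-enal and adds the two carbons that become middle C-3 and C-4.

**Step 4**
Reactants: 5 (E)-3-[3,4,5-tris(benzyloxy)phenyl]prop-2-enal
Product: 6 5-[(E)-3,3-dimethoxyprop-1-enyl]-1,2,3-tris(benzyloxy)benzene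
Conditions: HC(OMe)3, MeOH, pyridinium p-toluenesulfonate (cat.), rt
Reagents that add atoms: trimethyl orthoformate, COC(OC)OC
Why: Acid-catalysed acetalisation stores the future middle C-4 as a latent oxocarbenium ion and makes the alkene electron-rich enough for dioxirane epoxidation.

**Step 5**
Reactants: 6 5-[(E)-3,3-dimethoxyprop-1-enyl]-1,2,3-tris(benzyloxy)benzene
Product: 7 (2R,3S)-2-(dimethoxymethyl)-3-[3,4,5-tris(benzyloxy)phenyl]oxirane (trans)
Conditions: L-fructose-derived ketone catalyst (1,2:4,5-di-O-isopropylidene-β-L-erythro-2,3-hexodiulo-2,6-pyranose, 0.3 equiv), Oxone (2KHSO5·KHSO4·K2SO4), K2CO3, Bu4NHSO4, MeCN/CH2(OMe)2/aqueous buffer pH 10.5, 0 °C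
Reagents that add atoms: potassium peroxymonosulfate (KHSO5, the oxidant in Oxone), [K+].[O-]S(=O)(=O)OO
Why: Shi epoxidation of a trans-disubstituted styrene-type alkene through a spiro dioxirane transition state sets both epoxide carbons; the enantiomer of the usual D-fructose ketone is chosen because the D-ketone oxidises the opposite face of trans-β-substituted styrenes.

**Step 6**
Reactants: 8 2-bromobenzene-1,3-diol
Product: 9 3-(benzyloxy)-2-bromophenol
Conditions: BnBr (1.0 equiv), K2CO3, acetone, reflux; separation from diether and diol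
Reagents that add atoms: benzyl bromide, BrCc1ccccc1
Why: Williamson mono-etherification of a symmetrical diol can give only one mono-ether; the bromine marks the carbon between the two oxygens that becomes middle C-8.

**Step 7**
Reactants: 7 (2R,3S)-2-(dimethoxymethyl)-3-[3,4,5-tris(benzyloxy)phenyl]oxirane; 9 3-(benzyloxy)-2-bromophenol
Product: 10 (2R,3R)-3-[3-(benzyloxy)-2-bromophenoxy]-1,1-dimethoxy-3-[3,4,5-tris(benzyloxy)phenyl]propan-2-ol
Conditions: Cs2CO3 (0.3 equiv), DMF, 80 °C
Reagents that add atoms: none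
Why: Base-catalysed SN2 opening of the epoxide by the phenoxide at the benzylic carbon (the carbon next to the acetal is inductively deactivated and more hindered) proceeds with inversion, giving the erythro ether that is R at the future middle C-2 and keeps the epoxide oxygen as the C-3 hydroxyl (future 2,3-trans ring).

**Step 8**
Reactants: 4 3,4,5-tris(benzyloxy)benzaldehyde
Product: 11 ethyl (Z)-3-[3,4,5-tris(benzyloxy)phenyl]prop-2-enoate
Conditions: (PhO)2P(O)CH2CO2Et, NaH, THF, −78 → 0 °C
Reagents that add atoms: ethyl 2-(diphenoxyphosphoryl)acetate, CCOC(=O)CP(=O)(Oc1ccccc1)Oc1ccccc1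
Why: Z-selective Horner–Wadsworth–Emmons olefination with a diaryl phosphonoacetate, whose fast elimination from the kinetic adduct should give the cis-cinnamate.

**Step 9**
Reactants: 11 ethyl (Z)-3-[3,4,5-tris(benzyloxy)phenyl]prop-2-enoate
Product: 12 ethyl (2S,3S)-3-[3,4,5-tris(benzyloxy)phenyl]oxirane-2-carboxylate (cis)
Conditions: NaOCl (aq., pH 11.3), (S,S)-N,N'-bis(3,5-di-tert-butylsalicylidene)-1,2-cyclohexanediaminomanganese chloride [(S,S)-(salen)MnCl, 5 mol %], 4-phenylpyridine N-oxide (0.25 equiv), CH2Cl2, 0 °C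
Reagents that add atoms: sodium hypochlorite, [Na+].[O-]Cl
Why: Jacobsen epoxidation of a cis-disubstituted conjugated alkene with the (S,S)-catalyst should give the (2S,3S)-cis-glycidate, which fixes the future top C-3 directly and the future top C-2 after inversion.

**Step 10**
Reactants: 12 ethyl (2S,3S)-3-[3,4,5-tris(benzyloxy)phenyl]oxirane-2-carboxylate; 13 3-(benzyloxy)phenol
Product: 14 ethyl (2S,3R)-3-[3-(benzyloxy)phenoxy]-2-hydroxy-3-[3,4,5-tris(benzyloxy)phenyl]propanoate
Conditions: Cs2CO3 (0.3 equiv), DMF, 60 °C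
Reagents that add atoms: none
Why: SN2 opening of the glycidic ester by the phenoxide at the benzylic carbon with inversion converts the cis-epoxide into the threo aryl ether (R at the future top C-2, future 2,3-cis ring).

**Step 11**
Reactants: 14 ethyl (2S,3R)-3-[3-(benzyloxy)phenoxy]-2-hydroxy-3-[3,4,5-tris(benzyloxy)phenyl]propanoate
Product: 15 ethyl (2S,3R)-2-(benzyloxy)-3-[3-(benzyloxy)phenoxy]-3-[3,4,5-tris(benzyloxy)phenyl]propanoate
Conditions: BnBr, Ag2O, toluene, rt, dark
Reagents that add atoms: benzyl bromide, BrCc1ccccc1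
Why: Williamson etherification promoted by Ag2O is chosen because a strong base would eliminate the β-aryloxide from the ester enolate; it masks the future top 3-OH until the end.

**Step 12**
Reactants: 15 ethyl (2S,3R)-2-(benzyloxy)-3-[3-(benzyloxy)phenoxy]-3-[3,4,5-tris(benzyloxy)phenyl]propanoate
Product: 16 (2S,3R)-2-(benzyloxy)-3-[3-(benzyloxy)phenoxy]-3-[3,4,5-tris(benzyloxy)phenyl]propanal
Conditions: i-Bu2AlH (1.1 equiv), toluene, −78 °C; then aq. KNaC4H4O6
Reagents that add atoms: none
Why: Partial reduction of the ester with i-Bu2AlH at −78 °C, where the α-alkoxy-chelated aluminium hemiacetal survives until work-up, should give the aldehyde without epimerisation.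

**Step 13**
Reactants: 10 (2R,3R)-3-[3-(benzyloxy)-2-bromophenoxy]-1,1-dimethoxy-3-[3,4,5-tris(benzyloxy)phenyl]propan-2-ol; 16 (2S,3R)-2-(benzyloxy)-3-[3-(benzyloxy)phenoxy]-3-[3,4,5-tris(benzyloxy)phenyl]propanal
Product: 17 carbinol joining the two chains (both epimers at the new carbinol carbon)
Conditions: 10, n-BuLi (2.1 equiv), THF, −78 °C; then 16, −78 → −40 °C; then H2O; rapid filtration through Et3N-deactivated silica
Reagents that add atoms: none
Why: Bromine–lithium exchange (after deprotonation of the hydroxyl group by the first equivalent) followed by 1,2-addition of the aryllithium to the aldehyde forms the top C-4–middle C-8 bond exactly at the carbon between the two oxygens; the new carbinol centre is formed without control and is planarised in step 14.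

**Step 14**
Reactants: 17 carbinol joining the two chains; 3 3,5,7,3',4'-penta-O-benzyl-(−)-epicatechin
Product: 20 tetradeca-O-benzyl epirobinetinidol-(4β→8)-robinetinidol-(4α→8)-epicatechin (middle 3-OH free), via top-ring-closed acetal 18 (not isolated), via bis-cyclised 4-methoxyflavan 19 (not isolated)
Conditions: 3 (2.5 equiv), TMSOTf (0.3 equiv), 4 Å molecular sieves, CH2Cl2 (0.01 M in 17), −78 → −30 °C; then Et3N, aq. NaHCO3
Reagents that add atoms: none
Why: TMSOTf (through the triflic acid it releases) first ionises the carbinol of 17, whose carbon is benzylic to a ring with oxygen in both ortho positions, and the 3-(benzyloxy)phenyl ether closes the top pyran ring para to its benzyloxy group (18); the dimethyl acetal then gives an oxocarbenium ion at middle C-4 that is attacked by C-4a of the resorcinol-type ring (para to O-7, ortho to O-1), closing the middle pyran ring through the C-4a–C-4 bond (19), and renewed ionisation of the 4-methoxy group gives the flavan-4-yl cation that C-8 of 3 captures. The closest known reaction types are the dehydrative intramolecular Friedel–Crafts alkylation of electron-rich benzylic alcohols, the acetal-initiated Friedel–Crafts cyclisation of 3-aryloxypropanal acetals to 4-alkoxychromans and the Lewis-acid-mediated condensation of 4-alkoxyflavan-3-ols with flavan-3-ol nucleophiles. Both rings close in the 6-exo-trig mode at the cationic carbon (its C=aryl or C=O π bond stays outside the new ring), the arene reacting through its C-4a=C-8a bond. Top C-4 is controlled by C-3: allylic 1,3-strain with the ortho oxygens of the cation-bearing ring keeps H-3 in the plane of the cation, so the arene, delivered from the side of C-2, bonds anti to the 3-benzyloxy group (3,4-trans, 4R). Middle C-4 is controlled by C-3 as well, 3 adding to the ring-closed 2,3-trans cation anti to the C-3 oxygen (3,4-trans, 2,4-cis, 4S), and the same 1,3-strain model predicts the same isomer should 3 add to the oxocarbenium ion before the ring closes. The step needs chemoselectivity among three cations and several electron-rich rings: both ring closures are intramolecular and six-membered, C-4a is the only free ortho position of the middle ring, the top ring closure para to the benzyloxy group is the less hindered one, and benzylated epicatechin reacts at C-8 in preference to C-6.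

**Step 15**
Reactants: 20 tetradeca-O-benzyl epirobinetinidol-(4β→8)-robinetinidol-(4α→8)-epicatechin (middle 3-OH free)
Product: 21 3-ketone of the middle unit (2R,4S; 2,4-cis diaryl)
Conditions: Dess–Martin periodinane (1.5 equiv), pyridine, CH2Cl2, 0 °C → rt
Reagents that add atoms: none
Why: Dess–Martin oxidation of the only free hydroxyl group under pyridine buffering should give the 3-ketone without touching the two α-stereocentres, whose 2,4-cis arrangement (both aryl groups pseudo-equatorial) is also the more stable one.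

**Step 16**
Reactants: 21 3-ketone of the middle unit
Product: 22 tetradeca-O-benzyl epirobinetinidol-(4β→8)-epirobinetinidol-(4α→8)-epicatechin (middle unit 2R,3R,4S, 3-OH free)
Conditions: LiBH(s-Bu)3 (1.5 equiv), THF, −78 °C; then H2O
Reagents that add atoms: none
Why: Ketone reduction by a bulky trialkylborohydride, in which hydride should add from the face opposite to the cis-disposed aryl groups at C-2 and C-4, gives the axial (3R) alcohol and so the all-cis middle ring, as in the known conversion of catechin-type 3-ketones into epicatechin-type alcohols.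

**Step 17**
Reactants: 22 tetradeca-O-benzyl epirobinetinidol-(4β→8)-epirobinetinidol-(4α→8)-epicatechin
Product: 23 epirobinetinidol-(4β→8)-epirobinetinidol-(4α→8)-epicatechin (target)
Conditions: H2 (1 atm), Pd(OH)2/C, THF/MeOH/H2O, rt, exclusion of air on work-up
Reagents that add atoms: none
Why: Hydrogenolysis of all fourteen benzyl ethers over Pd(OH)2/C should leave the ring C–O bonds, the interflavan C–C bonds and every stereocentre untouched.

**Compound list**

1 | (−)-epicatechin, (2R,3R) | Oc1cc(O)c2c(c1)O[C@H](c1ccc(O)c(O)c1)[C@H](O)C2 | starting material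
2 | 5,7,3',4'-tetra-O-benzyl-(−)-epicatechin | c4ccccc4COc1cc(OCc4ccccc4)c2c(c1)O[C@H](c3ccc(OCc4ccccc4)c(OCc4ccccc4)c3)[C@H](O)C2 | intermediate
3 | 3,5,7,3',4'-penta-O-benzyl-(−)-epicatechin | c4ccccc4COc1cc(OCc4ccccc4)c2c(c1)O[C@H](c3ccc(OCc4ccccc4)c(OCc4ccccc4)c3)[C@H](OCc4ccccc4)C2 | intermediate
4 | 3,4,5-tris(benzyloxy)benzaldehyde | O=Cc1cc(OCc2ccccc2)c(OCc2ccccc2)c(OCc2ccccc2)c1 | starting material
5 | (E)-3-[3,4,5-tris(benzyloxy)phenyl]prop-2-enal | O=C/C=C/c1cc(OCc2ccccc2)c(OCc2ccccc2)c(OCc2ccccc2)c1 | intermediate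
6 | 5-[(E)-3,3-dimethoxyprop-1-enyl]-1,2,3-tris(benzyloxy)benzene | COC(OC)/C=C/c1cc(OCc2ccccc2)c(OCc2ccccc2)c(OCc2ccccc2)c1 | intermediate
7 | (2R,3S)-2-(dimethoxymethyl)-3-[3,4,5-tris(benzyloxy)phenyl]oxirane (trans) | COC(OC)[C@@H]1O[C@H]1c1cc(OCc2ccccc2)c(OCc2ccccc2)c(OCc2ccccc2)c1 | intermediate
8 | 2-bromobenzene-1,3-diol | Oc1cccc(O)c1Br | starting material
9 | 3-(benzyloxy)-2-bromophenol | Oc1cccc(OCc2ccccc2)c1Br | intermediate
10 | (2R,3R)-3-[3-(benzyloxy)-2-bromophenoxy]-1,1-dimethoxy-3-[3,4,5-tris(benzyloxy)phenyl]propan-2-ol | Brc1c(OCc4ccccc4)cccc1O[C@H](c3cc(OCc4ccccc4)c(OCc4ccccc4)c(OCc4ccccc4)c3)[C@@H](O)C(OC)OC | intermediate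
11 | ethyl (Z)-3-[3,4,5-tris(benzyloxy)phenyl]prop-2-enoate | CCOC(=O)/C=C\c1cc(OCc2ccccc2)c(OCc2ccccc2)c(OCc2ccccc2)c1 | intermediate
12 | ethyl (2S,3S)-3-[3,4,5-tris(benzyloxy)phenyl]oxirane-2-carboxylate (cis) | CCOC(=O)[C@H]1O[C@H]1c1cc(OCc2ccccc2)c(OCc2ccccc2)c(OCc2ccccc2)c1 | intermediate
13 | 3-(benzyloxy)phenol | Oc1cccc(OCc2ccccc2)c1 | starting material
14 | ethyl (2S,3R)-3-[3-(benzyloxy)phenoxy]-2-hydroxy-3-[3,4,5-tris(benzyloxy)phenyl]propanoate | c4ccccc4COc1cccc(c1)O[C@H](c3cc(OCc4ccccc4)c(OCc4ccccc4)c(OCc4ccccc4)c3)[C@H](O)C(=O)OCC | intermediate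
15 | ethyl (2S,3R)-2-(benzyloxy)-3-[3-(benzyloxy)phenoxy]-3-[3,4,5-tris(benzyloxy)phenyl]propanoate | c4ccccc4COc1cccc(c1)O[C@H](c3cc(OCc4ccccc4)c(OCc4ccccc4)c(OCc4ccccc4)c3)[C@H](OCc4ccccc4)C(=O)OCC | intermediate
16 | (2S,3R)-2-(benzyloxy)-3-[3-(benzyloxy)phenoxy]-3-[3,4,5-tris(benzyloxy)phenyl]propanal | c4ccccc4COc1cccc(c1)O[C@H](c3cc(OCc4ccccc4)c(OCc4ccccc4)c(OCc4ccccc4)c3)[C@H](OCc4ccccc4)C=O | intermediate
17 | (2R,3R)-2-(benzyloxy)-1-[2-(benzyloxy)-6-{[(1R,2R)-2-hydroxy-3,3-dimethoxy-1-(3,4,5-tris(benzyloxy)phenyl)propyl]oxy}phenyl]-3-[3-(benzyloxy)phenoxy]-3-[3,4,5-tris(benzyloxy)phenyl]propan-1-ol, both epimers at C-1 | c4ccccc4COc1cccc(c1)O[C@H](c3cc(OCc4ccccc4)c(OCc4ccccc4)c(OCc4ccccc4)c3)[C@H](OCc4ccccc4)C(O)c1c(OCc4ccccc4)cccc1O[C@H](c3cc(OCc4ccccc4)c(OCc4ccccc4)c(OCc4ccccc4)c3)[C@@H](O)C(OC)OC | intermediate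
18 | top-ring-closed acetal: (2R,3R,4R)-3,7-bis(benzyloxy)-4-[2-(benzyloxy)-6-{[(1R,2R)-2-hydroxy-3,3-dimethoxy-1-(3,4,5-tris(benzyloxy)phenyl)propyl]oxy}phenyl]-2-[3,4,5-tris(benzyloxy)phenyl]chroman (not isolated) | c4ccccc4COc1ccc2c(c1)O[C@H](c3cc(OCc4ccccc4)c(OCc4ccccc4)c(OCc4ccccc4)c3)[C@H](OCc4ccccc4)[C@H]2c1c(OCc4ccccc4)cccc1O[C@H](c3cc(OCc4ccccc4)c(OCc4ccccc4)c(OCc4ccccc4)c3)[C@@H](O)C(OC)OC | intermediate
19 | bis-cyclised 4-methoxyflavan: the (2R,3R,4R) top flavan of 18 bonded through C-4 to C-8 of a (2R,3S)-7-(benzyloxy)-4-methoxy-2-[3,4,5-tris(benzyloxy)phenyl]chroman-3-ol, both C-4 epimers of the methoxy carbon (not isolated) | c4ccccc4COc1ccc2c(c1)O[C@H](c3cc(OCc4ccccc4)c(OCc4ccccc4)c(OCc4ccccc4)c3)[C@H](OCc4ccccc4)[C@H]2c1c(OCc4ccccc4)ccc2c1O[C@H](c3cc(OCc4ccccc4)c(OCc4ccccc4)c(OCc4ccccc4)c3)[C@@H](O)C2OC | intermediate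
20 | tetradeca-O-benzyl epirobinetinidol-(4β→8)-robinetinidol-(4α→8)-epicatechin, middle 3-OH free: top 2R,3R,4R; middle 2R,3S,4S (2,3-trans-3,4-trans); bottom 2R,3R | c4ccccc4COc1ccc2c(c1)O[C@H](c3cc(OCc4ccccc4)c(OCc4ccccc4)c(OCc4ccccc4)c3)[C@H](OCc4ccccc4)[C@H]2c1c(OCc4ccccc4)ccc2c1O[C@H](c3cc(OCc4ccccc4)c(OCc4ccccc4)c(OCc4ccccc4)c3)[C@@H](O)[C@@H]2c1c(OCc4ccccc4)cc(OCc4ccccc4)c2c1O[C@H](c3ccc(OCc4ccccc4)c(OCc4ccccc4)c3)[C@H](OCc4ccccc4)C2 | intermediate
21 | 3-ketone of the middle unit of 20: top 2R,3R,4R; middle 2R,4S; bottom 2R,3R | c4ccccc4COc1ccc2c(c1)O[C@H](c3cc(OCc4ccccc4)c(OCc4ccccc4)c(OCc4ccccc4)c3)[C@H](OCc4ccccc4)[C@H]2c1c(OCc4ccccc4)ccc2c1O[C@H](c3cc(OCc4ccccc4)c(OCc4ccccc4)c(OCc4ccccc4)c3)C(=O)[C@@H]2c1c(OCc4ccccc4)cc(OCc4ccccc4)c2c1O[C@H](c3ccc(OCc4ccccc4)c(OCc4ccccc4)c3)[C@H](OCc4ccccc4)C2 | intermediate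
22 | tetradeca-O-benzyl epirobinetinidol-(4β→8)-epirobinetinidol-(4α→8)-epicatechin, middle 3-OH free: top 2R,3R,4R; middle 2R,3R,4S (all-cis); bottom 2R,3R | c4ccccc4COc1ccc2c(c1)O[C@H](c3cc(OCc4ccccc4)c(OCc4ccccc4)c(OCc4ccccc4)c3)[C@H](OCc4ccccc4)[C@H]2c1c(OCc4ccccc4)ccc2c1O[C@H](c3cc(OCc4ccccc4)c(OCc4ccccc4)c(OCc4ccccc4)c3)[C@H](O)[C@@H]2c1c(OCc4ccccc4)cc(OCc4ccccc4)c2c1O[C@H](c3ccc(OCc4ccccc4)c(OCc4ccccc4)c3)[C@H](OCc4ccccc4)C2 | intermediate
23 | epirobinetinidol-(4β→8)-epirobinetinidol-(4α→8)-epicatechin: top 2R,3R,4R; middle 2R,3R,4S; bottom 2R,3R | Oc1ccc2c(c1)O[C@H](c1cc(O)c(O)c(O)c1)[C@H](O)[C@H]2c1c(O)ccc2c1O[C@H](c1cc(O)c(O)c(O)c1)[C@H](O)[C@@H]2c1c(O)cc(O)c2c1O[C@H](c1ccc(O)c(O)c1)[C@H](O)C2 | target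

**Step count and risks**

Total step count: 17 steps. Longest linear sequence: 10 steps (steps 8 to 17: 4 → 11 → 12 → 14 → 15 → 16 → 17 → 20 → 21 → 22 → 23).

Steps most likely to fail:

Step 14. What may go wrong: capture of the first cation by 3 before the top ring closes, self-condensation of the cations with other electron-rich rings, substitution at C-6 of 3, or insufficient facial selectivity at middle C-4. Fallback, setting out from 17 and coming back at 20: the three bond formations are separated and the interflavan bond is made by an organolithium instead of a Friedel–Crafts substitution. Camphorsulfonic acid (cat.) in CH2Cl2 at 0 °C should ionise only the doubly activated carbinol of 17 and give 18 as an isolated compound. Mild hydrolysis of its acetal (aqueous trifluoroacetic acid, CH2Cl2, 0 °C) gives the α-hydroxy aldehyde F1. Separately, 3 is brominated with N-bromosuccinimide (CH2Cl2, −20 °C) to the 8-bromo derivative F2, whose aryllithium (n-BuLi, THF, −78 °C, used in excess) adds to F1 to give the diol F3 as a mixture of carbinol epimers. TMSOTf (cat.) at −78 °C then ionises only the benzylic carbinol of F3 and the middle ring closes by the same C-4a–C-4 Friedel–Crafts bond formation, the arene adding anti to the C-3 oxygen for the 1,3-strain reasons given above, to give 20.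

Step 13. What may go wrong: proton transfer from the hydroxyl group or from the benzylic ether C–H to the aryllithium, or slow addition of the doubly ortho-substituted aryllithium to the branched aldehyde, which would let enolisation and loss of aryloxide compete. Fallback, setting out from 9 and coming back at 18: the top flavan is built on a simple aryllithium first and the middle chain is attached afterwards. Phenol 9 is protected (MOMCl, i-Pr2NEt, CH2Cl2) as the methoxymethyl ether F4, which has no acidic proton. Bromine–lithium exchange on F4 (n-BuLi, THF, −78 °C) and addition to 16 give the carbinol F5. HCl in MeOH/CH2Cl2 closes the top pyran ring by dehydrative Friedel–Crafts alkylation (3,4-trans as in step 14) and removes the MOM group to give the phenol F6. Base-catalysed opening of epoxide 7 by F6 (Cs2CO3, DMF, 80 °C) gives 18, which is then submitted to the conditions of step 14.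

Step 16. What may go wrong: slow hydride transfer to a ketone flanked by two aryl-bearing carbons, so that enolisation towards C-2 or C-4 (epimerisation, already possible during step 15) or hydride delivery from the wrong face competes. Fallback, setting out from 20 and coming back at 22: the ketone is avoided and C-3 is inverted by SN2 displacement. Tf2O and pyridine (CH2Cl2, −20 °C) convert 20 into the equatorial triflate F7, which has no anti-periplanar hydrogen for elimination. Bu4NOAc in toluene displaces it with inversion to give the axial acetate F8, and K2CO3 in MeOH/THF releases 22.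

**Further compounds**

F1 | step 14 | α-hydroxy aldehyde from 18: (2R,3R)-2-hydroxy-3-aryloxy-3-[3,4,5-tris(benzyloxy)phenyl]propanal carried on the top flavan | c4ccccc4COc1ccc2c(c1)O[C@H](c3cc(OCc4ccccc4)c(OCc4ccccc4)c(OCc4ccccc4)c3)[C@H](OCc4ccccc4)[C@H]2c1c(OCc4ccccc4)cccc1O[C@H](c3cc(OCc4ccccc4)c(OCc4ccccc4)c(OCc4ccccc4)c3)[C@@H](O)C=O
F2 | step 14 | 8-bromo-3,5,7,3',4'-penta-O-benzyl-(−)-epicatechin | Brc1c(OCc4ccccc4)cc(OCc4ccccc4)c2c1O[C@H](c3ccc(OCc4ccccc4)c(OCc4ccccc4)c3)[C@H](OCc4ccccc4)C2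
F3 | step 14 | diol from F1 and lithiated F2 (both epimers at the new carbinol carbon) | c4ccccc4COc1ccc2c(c1)O[C@H](c3cc(OCc4ccccc4)c(OCc4ccccc4)c(OCc4ccccc4)c3)[C@H](OCc4ccccc4)[C@H]2c1c(OCc4ccccc4)cccc1O[C@H](c3cc(OCc4ccccc4)c(OCc4ccccc4)c(OCc4ccccc4)c3)[C@@H](O)C(O)c1c(OCc4ccccc4)cc(OCc4ccccc4)c2c1O[C@H](c3ccc(OCc4ccccc4)c(OCc4ccccc4)c3)[C@H](OCc4ccccc4)C2
F4 | step 13 | 1-(benzyloxy)-2-bromo-3-(methoxymethoxy)benzene | COCOc1cccc(OCc2ccccc2)c1Br
F5 | step 13 | (2R,3R)-2-(benzyloxy)-1-[2-(benzyloxy)-6-(methoxymethoxy)phenyl]-3-[3-(benzyloxy)phenoxy]-3-[3,4,5-tris(benzyloxy)phenyl]propan-1-ol (both C-1 epimers) | c4ccccc4COc1cccc(c1)O[C@H](c3cc(OCc4ccccc4)c(OCc4ccccc4)c(OCc4ccccc4)c3)[C@H](OCc4ccccc4)C(O)c1c(OCc4ccccc4)cccc1OCOC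
F6 | step 13 | 3-(benzyloxy)-2-[(2R,3R,4R)-3,7-bis(benzyloxy)-2-(3,4,5-tris(benzyloxy)phenyl)chroman-4-yl]phenol | c4ccccc4COc1ccc2c(c1)O[C@H](c3cc(OCc4ccccc4)c(OCc4ccccc4)c(OCc4ccccc4)c3)[C@H](OCc4ccccc4)[C@H]2c1c(OCc4ccccc4)cccc1O
F7 | step 16 | 3-O-triflate of the middle unit of 20 | c4ccccc4COc1ccc2c(c1)O[C@H](c3cc(OCc4ccccc4)c(OCc4ccccc4)c(OCc4ccccc4)c3)[C@H](OCc4ccccc4)[C@H]2c1c(OCc4ccccc4)ccc2c1O[C@H](c3cc(OCc4ccccc4)c(OCc4ccccc4)c(OCc4ccccc4)c3)[C@@H](OS(=O)(=O)C(F)(F)F)[C@@H]2c1c(OCc4ccccc4)cc(OCc4ccccc4)c2c1O[C@H](c3ccc(OCc4ccccc4)c(OCc4ccccc4)c3)[C@H](OCc4ccccc4)C2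
F8 | step 16 | 3-O-acetate of 22 (inverted, all-cis middle unit) | c4ccccc4COc1ccc2c(c1)O[C@H](c3cc(OCc4ccccc4)c(OCc4ccccc4)c(OCc4ccccc4)c3)[C@H](OCc4ccccc4)[C@H]2c1c(OCc4ccccc4)ccc2c1O[C@H](c3cc(OCc4ccccc4)c(OCc4ccccc4)c(OCc4ccccc4)c3)[C@H](OC(C)=O)[C@@H]2c1c(OCc4ccccc4)cc(OCc4ccccc4)c2c1O[C@H](c3ccc(OCc4ccccc4)c(OCc4ccccc4)c3)[C@H](OCc4ccccc4)C2
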